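The isoflavan is cut at the two bonds that tie the pyran ring to ring A, C4–C4a and O1–C8a. C3 bears two methylene arms, C2 (on O1) and C4 (on C4a), and ring A is a 3,5-dimethoxy-4-prenylphenyl unit whose two positions ortho to C8a are equivalent; O1, C2, C3 and C4 can therefore come from an oxetane with enantiotopic CH2 groups. One palladium/norbornene annulation alkylates an ortho C–H of the ring A iodide with an oxetane CH2 and etherifies the ipso carbon with the freed alkoxide, closing the pyran ring and setting C3. Its precursors are 5-iodo-1,3-dimethoxy-2-prenylbenzene and a 3-aryloxetane carrying ring B as bis-MOM 3-prenylresorcinol; deprotection and Teuber oxidation follow.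

Key step: step 7

Remarks on the chemistry
- Prenyl = 3-methylbut-2-en-1-yl. Isoflavan numbering is used (O1, C2, C3, C4, C4a, C5–C8, C8a; primed atoms for ring B). C3 is R in the target and in compounds 16–18 (CIP order C2 > C1′ > C4 > H).
- Assumption: the sense of induction of the enantiopure norbornene in step 7 cannot be predicted with confidence; the antipode that leads to the 3R product is the one to be used.
- Design points: the ring A iodide is made in two steps with its regiochemistry fixed by sterics. The only base that meets a C–Br bond before the planned exchange is an amide. The MOM groups are removed without a Brønsted acid. One mediator, an enantiopure bridgehead-substituted norbornene, is asked both to stop the sequence after one ortho alkylation and to choose between the enantiotopic CH2 groups.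

Step 1
Reactants: 1 1,3-dimethoxybenzene; 2 prenyl bromide
Product: 4 1,3-dimethoxy-2-(3-methylbut-2-en-1-yl)benzene, via (2,6-dimethoxyphenyl)lithium 3 (not isolated)
Conditions: n-BuLi, THF, 0 °C to rt; then 2, 0 °C to rt
Reagents that add atoms: none
Why: Directed ortho-metalation places lithium on the carbon between the two methoxy groups, and the aryllithium is alkylated at the primary carbon of the allylic bromide in an SN2 reaction.

Step 2
Reactants: 4 1,3-dimethoxy-2-(3-methylbut-2-en-1-yl)benzene
Product: 6 5-iodo-1,3-dimethoxy-2-(3-methylbut-2-en-1-yl)benzene, via arylboronic acid pinacol ester 5 (not isolated)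
Conditions: [Ir(OMe)(cod)]2 (1.5 mol%), 4,4′-di-tert-butyl-2,2′-bipyridine (3 mol%), B2pin2, THF, 80 °C; volatiles removed; CuI (10 mol%), 1,10-phenanthroline (20 mol%), KI (1.5 equiv), MeOH/H2O, air, 80 °C
Reagents that add atoms: bis(pinacolato)diboron, CC1(C)OB(OC1(C)C)B1OC(C)(C)C(C)(C)O1 (boron and pinacol of 5 only); potassium iodide, [K+].[I-]
Why: Iridium-catalysed C–H borylation is sterically controlled and should reach only the ring hydrogen that has no ortho substituent (para to the prenyl group), and the copper-mediated iododeboronation of the crude boronate with iodide under air puts iodine on that carbon without an electrophilic iodine reagent that would attack the hindered trisubstituted alkene.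

Step 3
Reactants: 7 4-bromobenzene-1,3-diol
Product: 8 1-bromo-2,4-bis(methoxymethoxy)benzene
Conditions: NaH (2.4 equiv), DMF, 0 °C; MOMCl (2.4 equiv), 0 °C to rt
Reagents that add atoms: chloromethyl methyl ether, COCCl
Why: Williamson-type O-alkylation of the bis-phenoxide with the chloromethyl ether gives the bis-acetal that masks both phenols and later directs the metalation.

Step 4
Reactants: 8 1-bromo-2,4-bis(methoxymethoxy)benzene; 2 prenyl bromide
Product: 10 1-bromo-2,4-bis(methoxymethoxy)-3-(3-methylbut-2-en-1-yl)benzene, via [3-bromo-2,6-bis(methoxymethoxy)phenyl]lithium 9 (not isolated)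
Conditions: LiN(i-Pr)2 (1.2 equiv), THF, −78 °C; then 2, −78 °C to rt
Reagents that add atoms: none
Why: Directed ortho-metalation with the non-nucleophilic amide base removes the proton flanked by both acetal oxygens while leaving the C–Br bond intact (lithium ends meta to bromine, so no aryne can form), and SN2 alkylation with the allylic bromide follows.

Step 5
Reactants: 10 1-bromo-2,4-bis(methoxymethoxy)-3-(3-methylbut-2-en-1-yl)benzene
Product: 13 [2,4-bis(methoxymethoxy)-3-(3-methylbut-2-en-1-yl)phenyl]boronic acid, via aryllithium 11 (not isolated), via lithium aryltriisopropoxyborate 12 (not isolated)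
Conditions: n-BuLi (1.05 equiv), THF, −78 °C; B(Oi-Pr)3, −78 °C to 0 °C; then aq. HCl to pH 5, 0 °C
Reagents that add atoms: triisopropyl borate, CC(C)OB(OC(C)C)OC(C)C; water, O
Why: Bromine–lithium exchange at low temperature outpaces deprotonation, the aryllithium is trapped by the borate as the ate complex, and mild hydrolysis releases the boronic acid (borylation of an organolithium).

Step 6
Reactants: 13 [2,4-bis(methoxymethoxy)-3-(3-methylbut-2-en-1-yl)phenyl]boronic acid; 14 3-iodooxetane
Product: 15 3-[2,4-bis(methoxymethoxy)-3-(3-methylbut-2-en-1-yl)phenyl]oxetane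
Conditions: NiI2 (6 mol%), trans-2-aminocyclohexanol hydrochloride (6 mol%), NaN(SiMe3)2 (2 equiv), i-PrOH, 80 °C
Reagents that add atoms: none
Why: Nickel-catalysed alkyl–aryl Suzuki–Miyaura coupling of a secondary alkyl iodide under amino alcohol ligation is the established way to 3-aryloxetanes from 3-iodooxetane, and the acetals, the alkene and the strained ether tolerate the basic alcoholic medium.

Step 7
Reactants: 6 5-iodo-1,3-dimethoxy-2-(3-methylbut-2-en-1-yl)benzene; 15 3-[2,4-bis(methoxymethoxy)-3-(3-methylbut-2-en-1-yl)phenyl]oxetane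
Product: 16 (3R)-3-[2,4-bis(methoxymethoxy)-3-(3-methylbut-2-en-1-yl)phenyl]-5,7-dimethoxy-6-(3-methylbut-2-en-1-yl)-3,4-dihydro-2H-chromene
Conditions: Pd(OAc)2 (10 mol%), XPhos (20 mol%), enantiopure 1-butylbicyclo[2.2.1]hept-2-ene (1 equiv), LiOTf (1 equiv), Cs2CO3 (2.5 equiv), toluene/1,4-dioxane, 100 °C
Reagents that add atoms: none
Why: Proposed new method: zerovalent palladium inserts into the C–I bond of 6, the norbornene inserts and one of the two equivalent ortho C–H bonds is palladated to give the aryl–norbornyl palladacycle of divalent palladium, which opens the lithium-coordinated oxetane at a CH2 group by SN2 oxidative addition to tetravalent palladium; reductive elimination forms C4–C4a, the bridgehead substituent forces extrusion of norbornene after this single alkylation, and the tethered alkoxide then binds the aryl divalent palladium centre. The closest known reaction type is the palladium/norbornene ortho-alkylation and ipso-etherification of aryl iodides with epoxides that delivers 2,3-dihydrobenzofurans, extended here to the less electrophilic but still strained four-membered ether, which cannot ionise to a benzylic cation because its aryl group sits on the carbon beta to oxygen. The pyran ring is closed as a formal [4+2] annulation, the C4–C3–C2–O1 chain of the oxetane being joined to C4a intermolecularly and then to C8a by C–O reductive elimination from a seven-membered oxapalladacycle. C3 is the only new stereocentre and is set at the oxidative addition, where the palladacycle, chiral through the enantiopure norbornene bound in it, selects one of the two enantiotopic CH2 groups of 15. The step needs mono-alkylation, which the bridgehead-substituted norbornene secures, needs no site selectivity on ring A because the mirror symmetry of 6 makes both ortho positions identical, and needs chemoselectivity over the two prenyl groups, which as trisubstituted alkenes should not compete with the strained norbornene for arylpalladium insertion.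

Step 8
Reactants: 16 (3R)-3-[2,4-bis(methoxymethoxy)-3-(3-methylbut-2-en-1-yl)phenyl]-5,7-dimethoxy-6-(3-methylbut-2-en-1-yl)-3,4-dihydro-2H-chromene
Product: 18 4-[(3R)-5,7-dimethoxy-6-(3-methylbut-2-en-1-yl)-3,4-dihydro-2H-chromen-3-yl]-2-(3-methylbut-2-en-1-yl)benzene-1,3-diol, via bis(trimethylsilyl) ether 17 (not isolated)
Conditions: Me3SiOTf (4 equiv), 2,2′-bipyridyl (6 equiv), MeCN, 0 °C to rt; then H2O, rt
Reagents that add atoms: trimethylsilyl trifluoromethanesulfonate, C[Si](C)(C)OS(=O)(=O)C(F)(F)F (silyl groups of 17 only)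
Why: Acetal cleavage under non-protic buffered conditions: the silyl triflate–bipyridyl pair converts aryl MOM ethers into aryl silyl ethers, which water hydrolyses, so no Brønsted acid strong enough to cyclise the 3′-prenyl group onto the flanking phenols is present and C3 is untouched.

Step 9
Reactants: 18 4-[(3R)-5,7-dimethoxy-6-(3-methylbut-2-en-1-yl)-3,4-dihydro-2H-chromen-3-yl]-2-(3-methylbut-2-en-1-yl)benzene-1,3-diol
Product: 19 5-[(3R)-5,7-dimethoxy-6-(3-methylbut-2-en-1-yl)-3,4-dihydro-2H-chromen-3-yl]-2-hydroxy-3-(3-methylbut-2-en-1-yl)cyclohexa-2,5-diene-1,4-dione (CNP0241224.1)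
Conditions: Fremy's salt, (KSO3)2NO (2.5 equiv), KH2PO4 buffer (pH 6–7), acetone/H2O, 0 °C to rt
Reagents that add atoms: Fremy's salt, (KSO3)2NO, [K+].[K+].[O]N(S(=O)(=O)[O-])S(=O)(=O)[O-]
Why: Teuber oxidation: the nitroxyl radical abstracts a phenolic hydrogen and a second equivalent oxygenates C5′, the only unsubstituted carbon that carries spin density (para to the 2′-OH, ortho to the 4′-OH), so that loss of imidodisulfonate gives the 2′,5′-quinone with the 4′-OH retained as the stable hydroxy-para-quinone tautomer, while ring A, which has no free phenol, and the stereocentre C3 are left alone.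

Compound list
1 | 1,3-dimethoxybenzene | COc1cccc(OC)c1 | starting material
2 | prenyl bromide (1-bromo-3-methylbut-2-ene) | CC(C)=CCBr | starting material
3 | (2,6-dimethoxyphenyl)lithium | [Li]c1c(OC)cccc1OC | intermediate (not isolated)
4 | 1,3-dimethoxy-2-(3-methylbut-2-en-1-yl)benzene | COc1cccc(OC)c1CC=C(C)C | intermediate
5 | 2-[3,5-dimethoxy-4-(3-methylbut-2-en-1-yl)phenyl]-4,4,5,5-tetramethyl-1,3,2-dioxaborolane | COc1cc(cc(OC)c1CC=C(C)C)B1OC(C)(C)C(C)(C)O1 | intermediate (not isolated)
6 | 5-iodo-1,3-dimethoxy-2-(3-methylbut-2-en-1-yl)benzene | COc1cc(I)cc(OC)c1CC=C(C)C | intermediate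
7 | 4-bromobenzene-1,3-diol (4-bromoresorcinol) | Oc1ccc(Br)c(O)c1 | starting material
8 | 1-bromo-2,4-bis(methoxymethoxy)benzene | COCOc1ccc(Br)c(OCOC)c1 | intermediate
9 | [3-bromo-2,6-bis(methoxymethoxy)phenyl]lithium | [Li]c1c(OCOC)ccc(Br)c1OCOC | intermediate (not isolated)
10 | 1-bromo-2,4-bis(methoxymethoxy)-3-(3-methylbut-2-en-1-yl)benzene | COCOc1ccc(Br)c(OCOC)c1CC=C(C)C | intermediate
11 | [2,4-bis(methoxymethoxy)-3-(3-methylbut-2-en-1-yl)phenyl]lithium | [Li]c1ccc(OCOC)c(CC=C(C)C)c1OCOC | intermediate (not isolated)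
12 | lithium [2,4-bis(methoxymethoxy)-3-(3-methylbut-2-en-1-yl)phenyl]tri(propan-2-yloxy)borate | [Li+].CC(C)O[B-](OC(C)C)(OC(C)C)c1ccc(OCOC)c(CC=C(C)C)c1OCOC | intermediate (not isolated)
13 | [2,4-bis(methoxymethoxy)-3-(3-methylbut-2-en-1-yl)phenyl]boronic acid | OB(O)c1ccc(OCOC)c(CC=C(C)C)c1OCOC | intermediate
14 | 3-iodooxetane | IC1COC1 | starting material
15 | 3-[2,4-bis(methoxymethoxy)-3-(3-methylbut-2-en-1-yl)phenyl]oxetane | C1OCC1c1ccc(OCOC)c(CC=C(C)C)c1OCOC | intermediate
16 | (3R)-3-[2,4-bis(methoxymethoxy)-3-(3-methylbut-2-en-1-yl)phenyl]-5,7-dimethoxy-6-(3-methylbut-2-en-1-yl)-3,4-dihydro-2H-chromene | COc1cc2c(c(OC)c1CC=C(C)C)C[C@H](c1ccc(OCOC)c(CC=C(C)C)c1OCOC)CO2 | intermediate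
17 | (3R)-3-[2,4-bis(trimethylsilyloxy)-3-(3-methylbut-2-en-1-yl)phenyl]-5,7-dimethoxy-6-(3-methylbut-2-en-1-yl)-3,4-dihydro-2H-chromene | COc1cc2c(c(OC)c1CC=C(C)C)C[C@H](c1ccc(O[Si](C)(C)C)c(CC=C(C)C)c1O[Si](C)(C)C)CO2 | intermediate (not isolated)
18 | 4-[(3R)-5,7-dimethoxy-6-(3-methylbut-2-en-1-yl)-3,4-dihydro-2H-chromen-3-yl]-2-(3-methylbut-2-en-1-yl)benzene-1,3-diol | COc1cc2c(c(OC)c1CC=C(C)C)C[C@H](c1ccc(O)c(CC=C(C)C)c1O)CO2 | intermediate
19 | 5-[(3R)-5,7-dimethoxy-6-(3-methylbut-2-en-1-yl)-3,4-dihydro-2H-chromen-3-yl]-2-hydroxy-3-(3-methylbut-2-en-1-yl)cyclohexa-2,5-diene-1,4-dione | COc1cc2c(c(OC)c1CC=C(C)C)C[C@H](C1=CC(=O)C(O)=C(CC=C(C)C)C1=O)CO2 | target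

Total step count: 9. Longest linear sequence: 7 steps (steps 3 to 9, from 4-bromoresorcinol 7).

Steps most likely to fail

1. Step 7 (the proposed new method). Several processes may defeat it:
- a second ortho alkylation, or retention of norbornene in the product, because ring A offers two free ortho positions;
- slow SN2 opening of the oxetane by the palladacycle;
- β-hydride elimination of the palladium alkoxide in place of C–O reductive elimination;
- Lewis-acid-triggered opening of the oxetane by the neighbouring 2′-acetal oxygen;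
- weak discrimination between the enantiotopic CH2 groups.

Fallback with known chemistry, setting out from 4 and 15 and coming back at 16. Boronate 5, made from 4 as in step 2 and isolated, is oxidised (H2O2, NaOH, THF/H2O, 0 °C) to 3,5-dimethoxy-4-(3-methylbut-2-en-1-yl)phenol F1. Mono-iodination of this phloroglucinol-type ring (I2, NaHCO3, THF/H2O, 0 °C) should give 2-iodo-3,5-dimethoxy-4-(3-methylbut-2-en-1-yl)phenol F2. Acetylation (Ac2O, pyridine) gives 2-iodo-3,5-dimethoxy-4-(3-methylbut-2-en-1-yl)phenyl acetate F3. Separately, oxetane 15 is opened enantioselectively with Me3SiBr under a chiral squaramide hydrogen-bond-donor catalyst (t-BuOMe, −78 °C, a temperature at which the aryl MOM acetals should survive); the catalyst antipode is chosen to give {(2R)-3-bromo-2-[2,4-bis(methoxymethoxy)-3-(3-methylbut-2-en-1-yl)phenyl]propoxy}trimethylsilane F4, and this step sets the stereocentre. Zinc insertion (Zn dust, LiCl, THF, 50 °C) gives {(2R)-2-[2,4-bis(methoxymethoxy)-3-(3-methylbut-2-en-1-yl)phenyl]-3-[(trimethylsilyl)oxy]propyl}zinc bromide F5. Negishi coupling with F3 (Pd(OAc)2, SPhos, THF, rt to 50 °C) forms C4–C4a and gives 2-{(2R)-2-[2,4-bis(methoxymethoxy)-3-(3-methylbut-2-en-1-yl)phenyl]-3-[(trimethylsilyl)oxy]propyl}-3,5-dimethoxy-4-(3-methylbut-2-en-1-yl)phenyl acetate F6. Methanolysis (K2CO3, MeOH, rt) removes acetate and silyl ether to give 2-{(2R)-2-[2,4-bis(methoxymethoxy)-3-(3-methylbut-2-en-1-yl)phenyl]-3-hydroxypropyl}-3,5-dimethoxy-4-(3-methylbut-2-en-1-yl)phenol F7. Mitsunobu cyclisation (PPh3, diisopropyl azodicarboxylate, THF, 0 °C to rt) closes O1–C2 without touching C3 and returns 16.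

2. Step 6. Protodeboronation of the electron-rich ortho-alkoxy boronic acid in the hot alkoxide medium and slow transmetalation next to the ortho substituent may leave little coupled product.

Fallback, setting out from bromide 10 and coming back at 15: the oxetane ring is built by cyclisation and not coupled as a preformed ring. Palladium-catalysed α-arylation of diethyl malonate with 10 (Pd(dba)2, P(t-Bu)3, K3PO4, toluene, 80 °C) gives diethyl 2-[2,4-bis(methoxymethoxy)-3-(3-methylbut-2-en-1-yl)phenyl]propanedioate F8. Reduction (LiAlH4, THF, 0 °C to rt) gives 2-[2,4-bis(methoxymethoxy)-3-(3-methylbut-2-en-1-yl)phenyl]propane-1,3-diol F9. One-pot monotosylation and intramolecular Williamson etherification (n-BuLi, TsCl, THF, 0 °C; then n-BuLi, 60 °C) proceeds through racemic 2-[2,4-bis(methoxymethoxy)-3-(3-methylbut-2-en-1-yl)phenyl]-3-hydroxypropyl 4-methylbenzenesulfonate F10 to the achiral oxetane 15.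

3. Step 9. Over-oxidation or oxidative coupling of the resorcinol, incomplete conversion of a lipophilic substrate in the aqueous medium, and acid-induced cyclisation of the hydroxyquinone onto the prenyl group during work-up may erode the yield.

Fallback, setting out from 18 and coming back at 19: the C5′ oxygen is introduced by formylation and Dakin oxidation instead of direct radical oxidation. Magnesium-mediated ortho-formylation (MgCl2, Et3N, paraformaldehyde, MeCN, reflux) can only occur at C5′, the single free position ortho to a phenol, and gives 5-[(3R)-5,7-dimethoxy-6-(3-methylbut-2-en-1-yl)-3,4-dihydro-2H-chromen-3-yl]-2,4-dihydroxy-3-(3-methylbut-2-en-1-yl)benzaldehyde F11. Dakin oxidation (H2O2, NaOH, H2O/THF, 0 °C, under argon) proceeds through 5-[(3R)-5,7-dimethoxy-6-(3-methylbut-2-en-1-yl)-3,4-dihydro-2H-chromen-3-yl]-2,4-dihydroxy-3-(3-methylbut-2-en-1-yl)phenyl formate F12 to 5-[(3R)-5,7-dimethoxy-6-(3-methylbut-2-en-1-yl)-3,4-dihydro-2H-chromen-3-yl]-3-(3-methylbut-2-en-1-yl)benzene-1,2,4-triol F13. This hydroxyhydroquinone is oxidised by air in buffered aqueous acetone (or by Ag2O) to 19.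

Further compounds
F1 | step 7 | 3,5-dimethoxy-4-(3-methylbut-2-en-1-yl)phenol | COc1cc(O)cc(OC)c1CC=C(C)C
F2 | step 7 | 2-iodo-3,5-dimethoxy-4-(3-methylbut-2-en-1-yl)phenol | COc1cc(O)c(I)c(OC)c1CC=C(C)C
F3 | step 7 | 2-iodo-3,5-dimethoxy-4-(3-methylbut-2-en-1-yl)phenyl acetate | COc1cc(OC(C)=O)c(I)c(OC)c1CC=C(C)C
F4 | step 7 | {(2R)-3-bromo-2-[2,4-bis(methoxymethoxy)-3-(3-methylbut-2-en-1-yl)phenyl]propoxy}trimethylsilane | BrC[C@H](c1ccc(OCOC)c(CC=C(C)C)c1OCOC)CO[Si](C)(C)C
F5 | step 7 | {(2R)-2-[2,4-bis(methoxymethoxy)-3-(3-methylbut-2-en-1-yl)phenyl]-3-[(trimethylsilyl)oxy]propyl}zinc bromide | Br[Zn]C[C@H](c1ccc(OCOC)c(CC=C(C)C)c1OCOC)CO[Si](C)(C)C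
F6 | step 7 | 2-{(2R)-2-[2,4-bis(methoxymethoxy)-3-(3-methylbut-2-en-1-yl)phenyl]-3-[(trimethylsilyl)oxy]propyl}-3,5-dimethoxy-4-(3-methylbut-2-en-1-yl)phenyl acetate | COc1cc(OC(C)=O)c(C[C@H](c2ccc(OCOC)c(CC=C(C)C)c2OCOC)CO[Si](C)(C)C)c(OC)c1CC=C(C)C
F7 | step 7 | 2-{(2R)-2-[2,4-bis(methoxymethoxy)-3-(3-methylbut-2-en-1-yl)phenyl]-3-hydroxypropyl}-3,5-dimethoxy-4-(3-methylbut-2-en-1-yl)phenol | COc1cc(O)c(C[C@H](c2ccc(OCOC)c(CC=C(C)C)c2OCOC)CO)c(OC)c1CC=C(C)C
F8 | step 6 | diethyl 2-[2,4-bis(methoxymethoxy)-3-(3-methylbut-2-en-1-yl)phenyl]propanedioate | CCOC(=O)C(C(=O)OCC)c1ccc(OCOC)c(CC=C(C)C)c1OCOC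
F9 | step 6 | 2-[2,4-bis(methoxymethoxy)-3-(3-methylbut-2-en-1-yl)phenyl]propane-1,3-diol | OCC(CO)c1ccc(OCOC)c(CC=C(C)C)c1OCOC
F10 | step 6 | 2-[2,4-bis(methoxymethoxy)-3-(3-methylbut-2-en-1-yl)phenyl]-3-hydroxypropyl 4-methylbenzenesulfonate (racemic) | Cc1ccc(cc1)S(=O)(=O)OCC(CO)c1ccc(OCOC)c(CC=C(C)C)c1OCOC
F11 | step 9 | 5-[(3R)-5,7-dimethoxy-6-(3-methylbut-2-en-1-yl)-3,4-dihydro-2H-chromen-3-yl]-2,4-dihydroxy-3-(3-methylbut-2-en-1-yl)benzaldehyde | COc1cc2c(c(OC)c1CC=C(C)C)C[C@H](c1cc(C=O)c(O)c(CC=C(C)C)c1O)CO2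
F12 | step 9 | 5-[(3R)-5,7-dimethoxy-6-(3-methylbut-2-en-1-yl)-3,4-dihydro-2H-chromen-3-yl]-2,4-dihydroxy-3-(3-methylbut-2-en-1-yl)phenyl formate | COc1cc2c(c(OC)c1CC=C(C)C)C[C@H](c1cc(OC=O)c(O)c(CC=C(C)C)c1O)CO2
F13 | step 9 | 5-[(3R)-5,7-dimethoxy-6-(3-methylbut-2-en-1-yl)-3,4-dihydro-2H-chromen-3-yl]-3-(3-methylbut-2-en-1-yl)benzene-1,2,4-triol | COc1cc2c(c(OC)c1CC=C(C)C)C[C@H](c1cc(O)c(O)c(CC=C(C)C)c1O)CO2
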